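**Retrosynthetic overview**
1. Target ⇐ global O-debenzylation of its tri-O-benzyl ether.
2. The only ring (the tetrahydrofuran) is opened at its O–CH2 bond: intramolecular Williamson etherification of an acyclic (S,S,S,S)-triol, benzylic OH of one half onto the primary carbon of the other half, no stereocentre touched.
3. Both benzylic C–O bonds and all four stereocentres are disconnected together: twofold reagent-controlled syn-hydration (asymmetric hydroboration–oxidation) of an achiral (E,E)-2,3-bis(arylidene)butane-1,4-diol mono-benzyl ether.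
4. That diene ⇐ mono-O-benzylation and alane reduction of the (E,E)-bis(arylidene)succinic acid ⇐ one-pot double Stobbe condensation of O-benzylvanillin (2 equiv) with diethyl succinate.
5. Ring order: a single ring, closed in the penultimate step after all stereocentres are in place.

Assumption: the SMILES is read as drawn, i.e. all four stereocentres S, with the aryl, CH2OH and CH(OH)Ar groups all cis on the tetrahydrofuran.
Assumption: the facial sense of IpcBH2 is assigned by analogy with simple trisubstituted alkenes (the reagent from (+)-α-pinene gives S carbinols there; the aryl group on the boron-bearing carbon swaps the CIP priorities here); if the sense proves opposite, the reagent from (+)-α-pinene is used instead.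

Step 1
Reactants: 1 4-(benzyloxy)-3-methoxybenzaldehyde (2 equiv); 2 diethyl succinate
Product: 3 (2E,3E)-2,3-bis[4-(benzyloxy)-3-methoxybenzylidene]succinic acid
Conditions: NaOEt (4.5 equiv), EtOH, reflux, 16 h; then aq HCl to pH 1; crystallise
Reagents that add atoms: none
Why: One-pot double Stobbe condensation, in which each aldol adduct lactonises onto the neighbouring ester and opens by E1cB, so both esters end as carboxylates and the favoured (E,E)-diene (aryl trans to CO2H) is obtained; no stereocentre is formed.

Step 2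
Reactants: 3 (2E,3E)-2,3-bis[4-(benzyloxy)-3-methoxybenzylidene]succinic acid
Product: 4 (2E,3E)-2,3-bis[4-(benzyloxy)-3-methoxybenzylidene]butane-1,4-diol
Conditions: AlH3 (from LiAlH4 and AlCl3, 3:1), THF, 0 °C to rt; aq potassium sodium tartrate work-up
Reagents that add atoms: none
Why: Alane reduction of the carboxylic acids is a clean 1,2-reduction that leaves the cinnamyl C=C bonds and the benzyl ethers alone, so the (E,E) geometry is kept.

Step 3
Reactants: 4 (2E,3E)-2,3-bis[4-(benzyloxy)-3-methoxybenzylidene]butane-1,4-diol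
Product: 5 (2E,3E)-4-(benzyloxy)-2,3-bis[4-(benzyloxy)-3-methoxybenzylidene]butan-1-ol
Conditions: Ag2O (1.5 equiv), BnBr (1.1 equiv), CH2Cl2, rt
Reagents that add atoms: benzyl bromide BrCc1ccccc1
Why: Ag2O-mediated Williamson monobenzylation of a symmetrical diol, where the second OH reacts much more slowly once the first is etherified; the two OH groups are homotopic, so only one mono-ether exists.

Step 4
Reactants: 5 (2E,3E)-4-(benzyloxy)-2,3-bis[4-(benzyloxy)-3-methoxybenzylidene]butan-1-ol
Product: 7 (1S,2S,3S,4S)-1,4-bis[4-(benzyloxy)-3-methoxyphenyl]-2-[(benzyloxy)methyl]-3-(hydroxymethyl)butane-1,4-diol, via tris(isopinocampheylboryl) adduct 6 (not isolated)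
Conditions: IpcBH2 (from (−)-α-pinene, 4 equiv), THF, −25 to 0 °C, 72 h; then NaOH, H2O2, 0 to 40 °C
Reagents that add atoms: hydrogen peroxide OO; monoisopinocampheylborane [BH2][C@H]1C[C@H]2C[C@@H]([C@@H]1C)C2(C)C (its atoms stay only in 6)
Why: Proposed new method: twofold reagent-controlled asymmetric hydroboration of a twisted (E,E)-2,3-disubstituted 1,4-diaryl-1,3-diene with IpcBH2, not yet shown on such dienes; because the two styrene units are nearly orthogonal they should react as two independent β,β-disubstituted styrenes, boron adds through the four-centre transition state to the less hindered benzylic CH terminus and hydrogen to the fully substituted carbon on the same face, so each E-alkene gives the like (S,S) pair, the same reagent face preference on both alkenes gives the S,S,S,S isomer (mismatched additions end up in the separable unlike diastereomer, which raises the ee of the like product), and alkaline H2O2 replaces each C–B by C–O with retention; closest known reaction type: Brown asymmetric hydroboration–oxidation of trisubstituted alkenes such as 1-phenylcycloalkenes with IpcBH2.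

Step 5
Reactants: 7 (1S,2S,3S,4S)-1,4-bis[4-(benzyloxy)-3-methoxyphenyl]-2-[(benzyloxy)methyl]-3-(hydroxymethyl)butane-1,4-diol
Product: 9 (S)-[4-(benzyloxy)-3-methoxyphenyl]{(3S,4S,5S)-5-[4-(benzyloxy)-3-methoxyphenyl]-4-[(benzyloxy)methyl]tetrahydrofuran-3-yl}methanol, via primary tosylate 8 (not isolated)
Conditions: TsCl (1.1 equiv), pyridine, DMAP (cat.), 0 °C to rt; then 50 °C
Reagents that add atoms: p-toluenesulfonyl chloride Cc1ccc(cc1)S(Cl)(=O)=O (its atoms stay only in 8)
Why: Selective sulfonylation of the only primary OH is followed by 5-exo-tet intramolecular Williamson etherification by the benzylic OH of the other half (the 1,3-related OH could only give an oxetane); no bond to a stereocentre is broken, so the ring closes with retention and all three ring substituents end up cis.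

Step 6
Reactants: 9 (S)-[4-(benzyloxy)-3-methoxyphenyl]{(3S,4S,5S)-5-[4-(benzyloxy)-3-methoxyphenyl]-4-[(benzyloxy)methyl]tetrahydrofuran-3-yl}methanol
Product: 10 (S)-(4-hydroxy-3-methoxyphenyl)[(3S,4S,5S)-5-(4-hydroxy-3-methoxyphenyl)-4-(hydroxymethyl)tetrahydrofuran-3-yl]methanol
Conditions: H2 (1 atm), Pd/C (10 wt %), EtOAc–EtOH, rt, stopped at complete O-debenzylation
Reagents that add atoms: none
Why: Catalytic hydrogenolysis under neutral conditions cleaves the two aryl benzyl ethers and the primary alkyl benzyl ether faster than the electron-rich benzylic C–O bonds of the ring and the carbinol, so no stereocentre is touched.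

**Compound list**
1 | 4-(benzyloxy)-3-methoxybenzaldehyde (O-benzylvanillin) | COc1cc(C=O)ccc1OCc1ccccc1 | starting material
2 | diethyl succinate | CCOC(=O)CCC(=O)OCC | starting material
3 | (2E,3E)-2,3-bis[4-(benzyloxy)-3-methoxybenzylidene]succinic acid | OC(=O)/C(=C/c1ccc(OCc2ccccc2)c(OC)c1)C(=C/c1ccc(OCc2ccccc2)c(OC)c1)\C(O)=O | intermediate
4 | (2E,3E)-2,3-bis[4-(benzyloxy)-3-methoxybenzylidene]butane-1,4-diol | OC/C(=C/c1ccc(OCc2ccccc2)c(OC)c1)C(=C/c1ccc(OCc2ccccc2)c(OC)c1)\CO | intermediate
5 | (2E,3E)-4-(benzyloxy)-2,3-bis[4-(benzyloxy)-3-methoxybenzylidene]butan-1-ol | OC/C(=C/c1ccc(OCc2ccccc2)c(OC)c1)C(=C/c1ccc(OCc2ccccc2)c(OC)c1)\COCc1ccccc1 | intermediate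
6 | tris(isopinocampheylboryl) adduct of 5 (boron on both benzylic carbons and on the primary oxygen; not isolated) | COc1cc([C@@H]([BH][C@H]4C[C@H]5C[C@@H]([C@@H]4C)C5(C)C)[C@H](CO[BH][C@H]4C[C@H]5C[C@@H]([C@@H]4C)C5(C)C)[C@@H](COCc2ccccc2)[C@H]([BH][C@H]4C[C@H]5C[C@@H]([C@@H]4C)C5(C)C)c2ccc(OCc3ccccc3)c(OC)c2)ccc1OCc1ccccc1 | intermediate
7 | (1S,2S,3S,4S)-1,4-bis[4-(benzyloxy)-3-methoxyphenyl]-2-[(benzyloxy)methyl]-3-(hydroxymethyl)butane-1,4-diol | COc1cc([C@@H](O)[C@H](CO)[C@@H](COCc2ccccc2)[C@H](O)c2ccc(OCc3ccccc3)c(OC)c2)ccc1OCc1ccccc1 | intermediate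
8 | primary 4-methylbenzenesulfonate of 7 (tosylate on the hydroxymethyl group; not isolated) | COc1cc([C@@H](O)[C@H](COS(=O)(=O)c2ccc(C)cc2)[C@@H](COCc2ccccc2)[C@H](O)c2ccc(OCc3ccccc3)c(OC)c2)ccc1OCc1ccccc1 | intermediate
9 | (S)-[4-(benzyloxy)-3-methoxyphenyl]{(3S,4S,5S)-5-[4-(benzyloxy)-3-methoxyphenyl]-4-[(benzyloxy)methyl]tetrahydrofuran-3-yl}methanol | COc1cc([C@@H](O)[C@@H]2CO[C@H](c3ccc(OCc4ccccc4)c(OC)c3)[C@@H]2COCc2ccccc2)ccc1OCc1ccccc1 | intermediate
10 | (S)-(4-hydroxy-3-methoxyphenyl)[(3S,4S,5S)-5-(4-hydroxy-3-methoxyphenyl)-4-(hydroxymethyl)tetrahydrofuran-3-yl]methanol | COc1cc([C@@H](O)[C@@H]2CO[C@H](c3ccc(O)c(OC)c3)[C@@H]2CO)ccc1O | target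

**Totals**
Total steps: 6. Longest linear sequence: 6 steps (from 1 and 2).

**Three steps most likely to fail, with fallbacks**

Step 1 is at risk because the one-pot double Stobbe condensation can stall after the first condensation and give low yields with this electron-rich aldehyde. The fallback builds the diene stepwise, setting out from 1 and 2 and coming back at 4. Stobbe condensation of 1 (1 equiv) with 2 (KOtBu, tBuOH) gives (E)-4-[4-(benzyloxy)-3-methoxyphenyl]-3-(ethoxycarbonyl)but-3-enoic acid F1. Esterification (EtI, K2CO3, DMF) gives diethyl (E)-2-[4-(benzyloxy)-3-methoxybenzylidene]succinate F2. A second Stobbe condensation of F2 with 1 (NaOEt, EtOH) gives (2E,3E)-2,3-bis[4-(benzyloxy)-3-methoxybenzylidene]succinic acid monoethyl ester F3, which AlH3 reduces directly to 4.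

Step 4, the proposed new step, is at risk in three ways: the facial selectivity of IpcBH2 on these hindered alkenes may be only moderate, the second B–H of a first-formed dialkylborane may add intramolecularly to the other alkene under substrate control, and the free OH consumes reagent. The fallback uses known chemistry, setting out from 5 and coming back at 7. Ordinary hydroboration with BH3·SMe2 (THF, 0 °C to rt) and NaOH/H2O2 oxidation gives the racemic like-triol rac-(1R*,2R*,3R*,4R*)-1,4-bis[4-(benzyloxy)-3-methoxyphenyl]-2-[(benzyloxy)methyl]-3-(hydroxymethyl)butane-1,4-diol F4. It is formed together with the racemic unlike-triol rac-(1S*,2S*,3R*,4R*)-1,4-bis[4-(benzyloxy)-3-methoxyphenyl]-2-[(benzyloxy)methyl]-3-(hydroxymethyl)butane-1,4-diol F5, which is removed on silica. F4 is then resolved by preparative chiral SFC, the (1S,2S,3S,4S) enantiomer being 7.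

Step 6 is at risk because prolonged hydrogenolysis, needed for the primary alkyl benzyl ether, may also cleave the benzylic C–O bond of the ring or of the carbinol once the phenols are free. The fallback sets out from 9 and comes back at 10, replacing hydrogenolysis by electron-transfer debenzylation with lithium 4,4'-di-tert-butylbiphenylide (LiDBB, THF, −78 °C, then NH4Cl). The carbinol is protected in situ as its alkoxide, and the aryl rings become electron-rich phenoxides that resist further reduction. This fallback makes no new compound (F0).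

**Further compounds**
F1 | step 1 | (E)-4-[4-(benzyloxy)-3-methoxyphenyl]-3-(ethoxycarbonyl)but-3-enoic acid | CCOC(=O)/C(=C/c1ccc(OCc2ccccc2)c(OC)c1)CC(O)=O
F2 | step 1 | diethyl (E)-2-[4-(benzyloxy)-3-methoxybenzylidene]succinate | CCOC(=O)/C(=C/c1ccc(OCc2ccccc2)c(OC)c1)CC(=O)OCC
F3 | step 1 | (2E,3E)-2,3-bis[4-(benzyloxy)-3-methoxybenzylidene]succinic acid monoethyl ester | CCOC(=O)/C(=C/c1ccc(OCc2ccccc2)c(OC)c1)C(=C/c1ccc(OCc2ccccc2)c(OC)c1)\C(O)=O
F4 | step 4 | racemic like-triol (7 and its enantiomer, 1:1) | COc1cc([C@@H](O)[C@H](CO)[C@@H](COCc2ccccc2)[C@H](O)c2ccc(OCc3ccccc3)c(OC)c2)ccc1OCc1ccccc1.COc1cc([C@H](O)[C@@H](CO)[C@H](COCc2ccccc2)[C@@H](O)c2ccc(OCc3ccccc3)c(OC)c2)ccc1OCc1ccccc1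
F5 | step 4 | racemic unlike-triol ((1S,2S,3R,4R) and (1R,2R,3S,4S), 1:1) | COc1cc([C@H](O)[C@@H](CO)[C@@H](COCc2ccccc2)[C@H](O)c2ccc(OCc3ccccc3)c(OC)c2)ccc1OCc1ccccc1.COc1cc([C@@H](O)[C@H](CO)[C@H](COCc2ccccc2)[C@@H](O)c2ccc(OCc3ccccc3)c(OC)c2)ccc1OCc1ccccc1
F0 | step 6 | none | none
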